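1. The pitfall was to read a catalysed flask in minutes, so I counted turnovers.

| setting | blue | red | flask |
|---|---|---|---|
| starting material | 0.050 M | 0.050 M | 0.050 M |
| reagent | 0.065 M | 0.033 M | 0.0650 M |
| free catalyst | 2.5 mM | 2.5 mM | 2.5 mM |
| remark | the very flask that is asked about, followed so far | run made earlier |  |
| time |  |  | 8.0 min |

blue run (percent of the starting material charged)

| time / s | target / % |
|---|---|
| 30.0 | 26 |
| 40.0 | 38 |
| 50.0 | 48 |
| 60.0 | 53 |
| 80.0 | 62 |
| 90.0 | 65 |

red run (percent of the starting material charged)

| time / min | target / % |
|---|---|
| 0.500 | 17 |
| 0.833 | 30 |
| 1.33 | 44 |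
| 2.00 | 47 |
| 2.50 | 48 |
| 4.00 | 43 |
| 6.00 | 31 |

(readings scatter by 2 percentage points)

* time up to 8.0 min at which target stands highest
* the amount of target, in percent of the starting material charged, at that time
* the first time at which target reaches 50%, in the same percent, in min

- steps thought possible: starting material + free catalyst <-> catalyst intermediate A; catalyst intermediate D -> free catalyst + target; catalyst intermediate C <-> by-product + catalyst intermediate D; reagent + catalyst intermediate A <-> catalyst intermediate B; target + free catalyst <-> isomer of the product + free catalyst; catalyst intermediate B -> catalyst intermediate C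

2. The charge asked c(starting material)/c(free catalyst) = 20.0 turnovers of each catalyst. In the blue run, target rose from 26% at 30.0 s to 48% at 50.0 s. That read 0.220 /s as the pace, turnovers per catalyst charged per second, an apparent turnover frequency.

3. Held throughout, that early pace covered the count in 1.52 min, which was my own reckoning.

4. I kept c(reagent) at 0.0650 M. The red run's 0.033 M stood below its c(starting material), which capped target at 66.0% at one reagent per turnover. In the blue charge, starting material was the limiting reagent. I also planned an early stop, as the red run's target fell from 48% at 2.50 min to 31% at 6.00 min.

5. The forecast gave 73% at 2.5 min, and 50% at 0.89 min, reading “target isomerising on free catalyst”. Its time was longer than my reckoned 1.52 min.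

6. The flask gave 71.8% at 2.26 min, and 50% at 0.986 min.

    starting material + free catalyst ⇌ catalyst intermediate A (K = 23.1 /M, k = 101 /M/s)
    catalyst intermediate D → free catalyst + target (k = 1.43 /s)
    catalyst intermediate C ⇌ by-product + catalyst intermediate D (K = 2.90 M, k = 0.561 /s)
    reagent + catalyst intermediate A ⇌ catalyst intermediate B (K = 16.3 /M, k = 718 /M/s)
    target + free catalyst ⇌ isomer of the product + free catalyst, rate k5*[free catalyst]*[target] forward; the back reaction follows from the equilibrium constant (K = 3.10, k = 1.85 /M/s)
    catalyst intermediate B → catalyst intermediate C (k = 1.42 /s)

By-product, one per turnover, stood at 0.0435 M at 2.26 min, a mean pace of 0.128 /s against the early 0.220 /s. One change that moved the count was free catalyst at 6.3 × 10⁻⁴ M, in a neighbour flask: the count became 79.4, or 6.01 min at the early pace, later than the forecast's 2.5 min. That neighbour flask at 8.00 min held target 71.9% against its best of 71.9%, starting material 15.7% and by-product 0.0420 M, a mean pace of 0.139 /s.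

Readings and results were computed with constants of no real substance; noise was put on by code.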